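**Retrosynthetic overview**

1. Target 23 ← Pinnick oxidation and acetal hydrolysis ← tricyclic chromanone acetal 20, in which the C5–OH / CO2H pair is masked as a 2‑methoxychroman (lactol methyl ether) ring.
2. The chromanone ring is cut at O1–C8a (ring closure) and C4–C4a: aryllithium from bromide 11 plus trans‑β‑lactone 17 in one pot (acylation, then SNAr of C8a–F by the liberated C2 alkoxide).
3. Enabling feature: C4=O is ortho to C8a on the benzene ring and β to O1, so O1–C2–C3–C4 is an aldol unit (a ring‑opened β‑lactone with both stereocentres preset). The ketone formed at C4a activates the neighbouring C8a–F, which is the only fluorine and is meta to the two other ring oxygens (on C5 and C7).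
4. Arene 11 ← 4‑bromo‑3,5‑difluoroanisole: SNAr F→OH, Pechmann coumarin at the only free ortho carbon (Br blocks the other and later becomes the lithiation site), CuH 1,4‑reduction for the benzylic centre, lactone → methyl acetal, lithiation–prenylation at the C–H between F and OMe. Lactone 17 ← ethyl (S)‑3‑hydroxybutanoate (Fráter–Seebach methylation, β‑lactonisation).
5. Ring order: benzene (bought) → lactone ring (Pechmann, later acetal) → chromanone pyranone ring (key step) → acetal ring opened last.

Key step: step 10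

Assumption: in step 3 the (S)‑ligand is taken to give the (4R)‑lactone by analogy with 4‑substituted coumarins; if the sense proves opposite, the (R)‑ligand is used and nothing else changes. Compounds 7, 8, 10, 11 and 18–21 are carried as C2 epimers at the temporary lactol/acetal carbon, which is destroyed in step 12.

**Route**

Step 1
Reactants: 1 4‑bromo‑3,5‑difluoroanisole
Product: 3 2‑bromo‑3‑fluoro‑5‑methoxyphenol, via aryl 2‑(trimethylsilyl)ethyl ether 2 (not isolated)
Conditions: Me3SiCH2CH2OH (1.05 equiv), KOt‑Bu (1.05 equiv), THF/DMPU, 60 °C; then TBAF, 60 °C; aq. HCl work‑up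
Reagents that add atoms: 2‑(trimethylsilyl)ethanol C[Si](C)(C)CCO
Why: SNAr (addition–elimination) of the primary alkoxide at one of the two equivalent C–F carbons of symmetric 1 (activated by ortho‑Br and meta‑F, mono‑substitution held by stoichiometry), then fluoride‑induced β‑fragmentation of the silylethyl ether to the phenol.

Step 2
Reactants: 3 2‑bromo‑3‑fluoro‑5‑methoxyphenol; 4 ethyl 3‑oxohexanoate
Product: 5 8‑bromo‑7‑fluoro‑5‑methoxy‑4‑propyl‑2H‑chromen‑2‑one
Conditions: MeSO3H, 25–45 °C
Reagents that add atoms: none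
Why: Pechmann condensation (transesterification, intramolecular hydroxyalkylation, dehydration); bromine blocks one ortho position, so ring closure can occur only at the carbon between OH and OMe, which fixes the whole substitution pattern.

Step 3
Reactants: 5 8‑bromo‑7‑fluoro‑5‑methoxy‑4‑propyl‑2H‑chromen‑2‑one
Product: 6 (4R)‑8‑bromo‑7‑fluoro‑5‑methoxy‑4‑propylchroman‑2‑one
Conditions: Cu(OAc)2·H2O (3 mol%), (S)‑DTBM‑SEGPHOS (3 mol%), HSiMe(OEt)2 (1.5 equiv), t‑BuOH (1.2 equiv), toluene, 0 °C
Reagents that add atoms: none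
Why: CuH‑catalysed asymmetric conjugate reduction of a 4‑substituted coumarin, in which the ligated copper hydride delivers H to one face of C4 (ligand control sets the benzylic centre) and t‑BuOH releases the lactone from the copper enolate.

Step 4
Reactants: 6 (4R)‑8‑bromo‑7‑fluoro‑5‑methoxy‑4‑propylchroman‑2‑one
Product: 7 (4R)‑8‑bromo‑7‑fluoro‑5‑methoxy‑4‑propylchroman‑2‑ol (lactol)
Conditions: DIBAL‑H (1.1 equiv), CH2Cl2, −78 °C; Rochelle salt work‑up
Reagents that add atoms: none
Why: partial hydride reduction of the aryl lactone stops at the tetrahedral aluminate at −78 °C and gives the lactol on work‑up; C4 is not touched.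

Step 5
Reactants: 7 (4R)‑8‑bromo‑7‑fluoro‑5‑methoxy‑4‑propylchroman‑2‑ol
Product: 8 (4R)‑8‑bromo‑7‑fluoro‑2,5‑dimethoxy‑4‑propylchromane
Conditions: MeOH, PPTS (cat.), 3 Å MS, rt
Reagents that add atoms: methanol CO
Why: acid‑catalysed lactol‑to‑acetal exchange through the cyclic oxocarbenium ion (Fischer‑type acetalisation) masks the latent aldehyde/phenol pair as a base‑stable mixed acetal.

Step 6
Reactants: 8 (4R)‑8‑bromo‑7‑fluoro‑2,5‑dimethoxy‑4‑propylchromane; 9 prenyl bromide
Product: 11 (4R)‑8‑bromo‑7‑fluoro‑2,5‑dimethoxy‑6‑(3‑methylbut‑2‑enyl)‑4‑propylchromane, via C6 aryllithium 10 (not isolated)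
Conditions: LDA (1.1 equiv), THF, −78 °C; CuBr·SMe2 (10 mol%), 9, −78 → 0 °C
Reagents that add atoms: none
Why: directed ortho‑lithiation at the only aromatic C–H (acidified by the flanking F and OMe; the bromine is meta and untouched at −78 °C), then Cu‑catalysed SN2 allylation at the unhindered CH2 end of prenyl bromide, which should give the linear prenyl group.

Step 7
Reactants: 12 ethyl (S)‑3‑hydroxybutanoate
Product: 14 ethyl (2S,3S)‑3‑hydroxy‑2‑methylbutanoate, via dilithio alkoxide enolate 13 (not isolated)
Conditions: LDA (2.2 equiv), THF, −50 → −20 °C; MeI, DMPU, −78 → 0 °C; NH4Cl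
Reagents that add atoms: iodomethane CI
Why: Fráter–Seebach alkylation, in which the chelated alkoxide–enolate is methylated anti to the C3 methyl group, so the pool‑derived (3S) centre sets (2S).

Step 8
Reactants: 14 ethyl (2S,3S)‑3‑hydroxy‑2‑methylbutanoate
Product: 15 (2S,3S)‑3‑hydroxy‑2‑methylbutanoic acid
Conditions: LiOH, THF/H2O, 0 °C → rt; HCl to pH 2
Reagents that add atoms: lithium hydroxide [Li+].[OH-]
Why: ester saponification under conditions too mild for retro‑aldol cleavage or α‑epimerisation of the β‑hydroxy acid.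

Step 9
Reactants: 15 (2S,3S)‑3‑hydroxy‑2‑methylbutanoic acid
Product: 17 (3S,4S)‑3,4‑dimethyloxetan‑2‑one (trans), via carboxylic sulfonic mixed anhydride 16 (not isolated)
Conditions: PhSO2Cl (2 equiv), pyridine, 0 °C
Reagents that add atoms: none
Why: β‑lactonisation by carboxyl activation, where the hydroxyl attacks the acyl carbon of the mixed anhydride (4‑exo‑trig); no bond to either stereocentre is broken, so the anti acid gives the trans lactone.

Step 10
Reactants: 11 (4R)‑8‑bromo‑7‑fluoro‑2,5‑dimethoxy‑6‑(3‑methylbut‑2‑enyl)‑4‑propylchromane; 17 (3S,4S)‑3,4‑dimethyloxetan‑2‑one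
Product: 20 tricyclic chromanone acetal [(2S,3S)‑7‑methoxy‑2,3‑dimethyl‑8‑prenylchroman‑4‑one whose O5 and C6 are bridged by –CH(OMe)–CH2–(R)‑CH(Pr)–], via C8 aryllithium 18 (not isolated), via lithium aldolate 19 (not isolated)
Conditions: t‑BuLi (2.05 equiv), Et2O/THF, −78 °C; 17 (1.05 equiv), −78 °C; DMPU, −78 °C → rt; NH4Cl
Reagents that add atoms: none
Why: Br/Li exchange gives aryllithium 18 (flanked by F and the acetal oxygen, kept at −78 °C to prevent LiF loss), which attacks the strained acyl carbon of 17 with acyl–oxygen cleavage to give ketone alkoxide 19; the ketone just formed at C4a turns the neighbouring C8a–F into an SNAr site, and the alkoxide closes O1–C8a through a Meisenheimer adduct with loss of LiF. The closest known reaction types are the acyl C–O opening of β‑lactones by hard organolithium nucleophiles to β‑hydroxy ketones and the intramolecular SNAr etherification of 2‑fluoroaryl ketones by a β‑alkoxide. The pyranone ring closes 6‑exo‑trig at an sp2 carbon by addition–elimination, the C4–C4a bond having been made intermolecularly just before. No stereocentre is created: C2 and C3 come from 17 with retention because neither the C2–O nor the C3–H bond is broken (the neighbouring oxyanion disfavours enolisation of 19, and the cyclisation consumes the only base). Regiochemistry needs no control because 19 carries a single fluorine ortho to the acyl group and the other ortho substituent is a non‑leaving aryl ether oxygen. Single addition is secured by the hindered 2,6‑disubstituted aryl ketone and the low temperature.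

Step 11
Reactants: 20 tricyclic chromanone acetal
Product: 21 tricyclic chromanone lactol (OMe of the acetal replaced by OH)
Conditions: AcOH/THF/H2O (3:1:1), 40 °C
Reagents that add atoms: water O
Why: mild aqueous‑acid hydrolysis of the mixed aryl alkyl acetal through the oxocarbenium ion; the prenyl alkene, the β‑aryloxy ketone and C3 should be stable to dilute acetic acid.

Step 12
Reactants: 21 tricyclic chromanone lactol
Product: 23 (3R)‑3‑[(2S,3S)‑5‑hydroxy‑7‑methoxy‑2,3‑dimethyl‑8‑(3‑methylbut‑2‑enyl)‑4‑oxochroman‑6‑yl]hexanoic acid, via ring‑opened hydroxy aldehyde 22 (not isolated)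
Conditions: NaClO2, NaH2PO4, 2‑methyl‑2‑butene, t‑BuOH/H2O, 0 °C → rt
Reagents that add atoms: sodium chlorite [Na+].[O-]Cl=O
Why: Pinnick oxidation of the aldehyde tautomer of the lactol (ring–chain equilibrium pulled open by the C5–OH···O=C4 hydrogen bond) with an HOCl scavenger, which should spare the prenyl group and the fully substituted arene and avoids any base that could epimerise C3 or open the chromanone.

**Compound list**

1 | 4‑bromo‑3,5‑difluoroanisole | COc1cc(F)c(Br)c(F)c1 | starting material
2 | [2‑(2‑bromo‑3‑fluoro‑5‑methoxyphenoxy)ethyl]trimethylsilane | COc1cc(F)c(Br)c(OCC[Si](C)(C)C)c1 | intermediate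
3 | 2‑bromo‑3‑fluoro‑5‑methoxyphenol | COc1cc(O)c(Br)c(F)c1 | intermediate
4 | ethyl 3‑oxohexanoate | CCCC(=O)CC(=O)OCC | starting material
5 | 8‑bromo‑7‑fluoro‑5‑methoxy‑4‑propyl‑2H‑chromen‑2‑one | CCCC1=CC(=O)Oc2c1c(OC)cc(F)c2Br | intermediate
6 | (4R)‑8‑bromo‑7‑fluoro‑5‑methoxy‑4‑propylchroman‑2‑one | CCC[C@@H]1CC(=O)Oc2c1c(OC)cc(F)c2Br | intermediate
7 | (4R)‑8‑bromo‑7‑fluoro‑5‑methoxy‑4‑propylchroman‑2‑ol (C2 epimers) | CCC[C@@H]1CC(O)Oc2c1c(OC)cc(F)c2Br | intermediate
8 | (4R)‑8‑bromo‑7‑fluoro‑2,5‑dimethoxy‑4‑propylchromane (C2 epimers) | CCC[C@@H]1CC(OC)Oc2c1c(OC)cc(F)c2Br | intermediate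
9 | prenyl bromide (1‑bromo‑3‑methylbut‑2‑ene) | CC(C)=CCBr | starting material
10 | C6 aryllithium of 8 | CCC[C@@H]1CC(OC)Oc2c1c(OC)c([Li])c(F)c2Br | intermediate
11 | (4R)‑8‑bromo‑7‑fluoro‑2,5‑dimethoxy‑6‑(3‑methylbut‑2‑enyl)‑4‑propylchromane | CCC[C@@H]1CC(OC)Oc2c1c(OC)c(CC=C(C)C)c(F)c2Br | intermediate
12 | ethyl (S)‑3‑hydroxybutanoate | CCOC(=O)C[C@H](C)O | starting material
13 | dilithio alkoxide enolate of 12 | CCOC(O[Li])=C[C@H](C)O[Li] | intermediate
14 | ethyl (2S,3S)‑3‑hydroxy‑2‑methylbutanoate | CCOC(=O)[C@@H](C)[C@H](C)O | intermediate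
15 | (2S,3S)‑3‑hydroxy‑2‑methylbutanoic acid | OC(=O)[C@@H](C)[C@H](C)O | intermediate
16 | benzenesulfonic (2S,3S)‑3‑hydroxy‑2‑methylbutanoic anhydride | O=S(=O)(OC(=O)[C@@H](C)[C@H](C)O)c1ccccc1 | intermediate
17 | (3S,4S)‑3,4‑dimethyloxetan‑2‑one | C[C@@H]1OC(=O)[C@H]1C | intermediate
18 | C8 aryllithium from 11 | CCC[C@@H]1CC(OC)Oc2c1c(OC)c(CC=C(C)C)c(F)c2[Li] | intermediate
19 | lithium aldolate (aryl ketone with β‑OLi, F still in place) | CCC[C@@H]1CC(OC)Oc2c1c(OC)c(CC=C(C)C)c(F)c2C(=O)[C@@H](C)[C@H](C)O[Li] | intermediate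
20 | tricyclic chromanone acetal | CCC[C@@H]1CC(OC)Oc2c1c(OC)c(CC=C(C)C)c1O[C@@H](C)[C@H](C)C(=O)c12 | intermediate
21 | tricyclic chromanone lactol | CCC[C@@H]1CC(O)Oc2c1c(OC)c(CC=C(C)C)c1O[C@@H](C)[C@H](C)C(=O)c12 | intermediate
22 | ring‑opened hydroxy aldehyde | CCC[C@H](CC=O)c1c(O)c2c(c(CC=C(C)C)c1OC)O[C@@H](C)[C@H](C)C2=O | intermediate
23 | (3R)‑3‑[(2S,3S)‑5‑hydroxy‑7‑methoxy‑2,3‑dimethyl‑8‑(3‑methylbut‑2‑enyl)‑4‑oxochroman‑6‑yl]hexanoic acid | CCC[C@H](CC(=O)O)c1c(O)c2c(c(CC=C(C)C)c1OC)O[C@@H](C)[C@H](C)C2=O | target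

**Step count and risks**

Total step count: 12. Longest linear sequence: 9 (steps 1–6, 10, 11, 12); steps 7–9 make the lactone branch.

Steps most likely to fail:

1. Step 10. Three processes could compete: proton transfer from the lactone (enolisation and β‑elimination) instead of carbonyl addition, loss of LiF from the ortho‑fluoroaryllithium if the temperature rises before acylation, and slow SNAr on the electron‑rich ring, which would allow retro‑aldol cleavage or C3 epimerisation of the aldolate. Fallback, setting out from bromide 11 and ester 14: the ester is converted with MeNHOMe·HCl/i‑PrMgCl into hydroxy Weinreb amide F1 and silylated (TBSCl, imidazole) to silyl ether F2. Bromide 11 is lithiated as before and acylated with F2 to give the isolable silyloxy ketone F3. TBAF in THF then removes the silyl group, and the alkoxide formed closes onto C8a–F under nearly neutral conditions, returning to the route at 20.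

2. Step 2. The electrophilic ring closure at the carbon flanked by OH and OMe may be sluggish on the halogen‑deactivated phenol, with sulfonation or acid‑induced bromine migration taking over. Fallback, setting out from phenol 3: esterification with hex‑2‑ynoic acid (DCC, DMAP) gives aryl hex‑2‑ynoate F4. Pd(OAc)2‑catalysed intramolecular alkyne hydroarylation in TFA/CH2Cl2 then forms the C4–C4a bond at the same, only free, ortho carbon and returns to the route at coumarin 5.

3. Step 3. Facial discrimination at C4 may be poor next to the peri 5‑OMe group, and over‑reduction of the aryl lactone may occur (any lactol formed converges at step 4, but low enantioselectivity would not). Fallback, setting out from phenol 3: Pd(OAc)2/TFA annulation with ethyl propiolate gives the 4‑unsubstituted coumarin F5. Cu‑catalysed asymmetric conjugate addition of n‑PrMgBr (CuBr·SMe2, Josiphos‑type ferrocenyl diphosphine, t‑BuOMe, −72 °C) then introduces the propyl group and the benzylic stereocentre in one C–C bond formation, returning to the route at lactone 6.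

Further compounds
F1 | step 10 | (2S,3S)‑3‑hydroxy‑N‑methoxy‑N,2‑dimethylbutanamide | CON(C)C(=O)[C@@H](C)[C@H](C)O
F2 | step 10 | (2S,3S)‑3‑(tert‑butyldimethylsilyloxy)‑N‑methoxy‑N,2‑dimethylbutanamide | CON(C)C(=O)[C@@H](C)[C@H](C)O[Si](C)(C)C(C)(C)C
F3 | step 10 | silyloxy ketone (aryl ketone from 11 and F2, F still in place) | CCC[C@@H]1CC(OC)Oc2c1c(OC)c(CC=C(C)C)c(F)c2C(=O)[C@@H](C)[C@H](C)O[Si](C)(C)C(C)(C)C
F4 | step 2 | 2‑bromo‑3‑fluoro‑5‑methoxyphenyl hex‑2‑ynoate | CCCC#CC(=O)Oc1cc(OC)cc(F)c1Br
F5 | step 3 | 8‑bromo‑7‑fluoro‑5‑methoxy‑2H‑chromen‑2‑one | COc1cc(F)c(Br)c2OC(=O)C=Cc12
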